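Target and isomer of the product: set one against the other at a stated time, and read how the total shares out at that time. Both start from none, so the ratio of their gains up to any reading is the ratio of their amounts at that reading.

| setting | winter | flask |
|---|---|---|
| substrate | 2.1 M | 1.5 M |
| gas phase | 200 mM (held) | 200 mM (held) |
| remark | run made earlier |  |
| time |  | 6.0 min |

winter run (percent of the substrate charged)

| time / min | target / % | isomer of the product / % |
|---|---|---|
| 1.00 | 2.5 | 2.6 |
| 2.00 | 4.7 | 3.5 |
| 3.00 | 7.7 | 6.5 |
| 4.00 | 9.0 | 11.3 |
| 5.00 | 11.8 | 15.3 |
| 6.00 | 12.9 | 16.8 |

(each reading ± 1 percentage point)

- what was read earlier has a scatter of 1 percentage point, one standard deviation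
- at the start none of the gas phase is in solution
- the reaction counts as stopped when no species that holds the substrate changes by six tenths of a point or more over the second half of the time

* at 6.0 min, what has stopped the reaction, if anything has (it is still moving / forward and back rates have come level / all of the substrate has reacted)
* how much target there is at 6.0 min, in percent of the substrate charged
* how much isomer of the product there is at 6.0 min, in percent of the substrate charged

Run the winter flask slowly. In the first instants the gas still has to enter the solution, yet at 1.00 min target 2.5% and isomer 2.6% already stand level within the scatter, and readings this coarse show no lag for certain. In the middle, at 3.00 min, isomer 6.5% trails target 7.7%. Towards the end the ratio reads 1.26, 1.30, 1.30, and a scatter of 1 percentage point on each reading leaves it open whether the ratio is still climbing. Pool the readings from 4.00 min on: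

isomer / target = 1.29

Call this the split ratio: isomer per target as read late in the winter run, a reading that belongs to those times and is no constant.

Over its second half the winter run gained 5.2 points of target, so expect the new flask to be moving too. Assume first order in substrate at the same gas level, which carries the winter percentages over unchanged. Then divide by the split ratio:

total = 29.7%
target = total / (1 + split ratio) = 13.0%
isomer = total − target = 16.7%

The forecast says it is still moving, with target 14% (10.5% to 19%) and isomer 18% (13.5% to 25%): “I take first order as the central case”. Its target stands above mine, and so does its isomer.

The flask gives: it is still moving, target 13.9%, isomer 17.3%.

    gas phase ⇌ dissolved gas, rate k1*(csat - [dissolved gas]) (kL = 0.0290 /s)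
    substrate + dissolved gas → target (k = 0.00740 /M/s)
    target ⇌ isomer of the product (K = 1.50, k = 0.0210 /s)

In this flask target and isomer relax towards each other by their own step alone with a half-life of 0.330 min, both directions counted, which is short against its 6.0 min. Multiply the flask's target by the split ratio and get 17.9% of isomer, against 17.3% found. Now take the same charge left until 25 min, with target 34.1%: the split ratio gives 44.0% of isomer, and that flask holds 50.2%.

(All runs were generated by integration with constants of no real substance; noise was put on by code.)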